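Remark on the chemistry: the target SMILES carries no axial descriptor, so the B–C axis (the only axis between two unsymmetrical rings) is treated as unspecified and the product is taken as the racemic or freely equilibrating material.

## Analysis of the target

Target 13 (C24H17ClO12) is a linear quaterphenyl A–B–C–D in which four phloroglucinol units are joined carbon to carbon through meta-related positions, so that all twelve oxygens are free phenols. Rings A and D are terminal 2,4,6-trihydroxyphenyl groups. Ring B (B1 bonded to ring C, B3 bonded to ring A) is a 2,4,6-trihydroxy-1,3-phenylene that keeps one hydrogen at B5, and ring C (C1 to ring B, C3 to ring D) is the same unit with chlorine at C5 and no hydrogen on carbon. There is no stereocentre; each of the three biaryl axes has four ortho oxygen substituents, and only the B–C axis could be stereogenic. The compound is an electron-rich polyphenol that oxidises easily as its phenolate, and the aryl C–Cl bond must survive every metal-mediated step, so the oxygens are carried as methyl ethers or created late. The difficulty lies in three tetra-ortho-substituted biaryl bonds, in placing one chlorine on one inner ring, and in the fact that the halves A–B and D–C differ only by H against Cl. The strategy rests on B1 and D1: each is flanked by two hydroxyl-bearing carbons (B2/B6, D2/D6), which is the oxidation pattern of the central carbon of an arylmalonate, while B3–B4–B5 and D3–D4–D5 map onto the CH2–CO–CH2 unit of a 3-oxoglutarate.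

## Retrosynthetic reasoning

**13 to 12.** The last disconnection is of six O–methyl bonds, three on ring A and three on ring C. These methyl groups come with 1,3,5-trimethoxybenzene 1, the source of both rings, and they keep ring C from behaving as a phenol in the arylation. The forward step is a Lewis-acid dealkylation of six aryl ethers that must leave the C–Cl bond alone.

**12 to 10 and 11.** The A–B biaryl bond is cut next. It is the only bond that makes the two halves different, so it is formed as late as possible and everything before it is symmetric about ring C. In the terphenyl hexaol 10, rings B and D are free phloroglucinols with four equivalent C–H positions, each between two hydroxyl groups. That is the substrate type for ortho-arylation by the aryllead reagent 11. The forward reaction has to transfer one 2,4,6-trimethoxyphenyl group and stop there. Reagent 11 goes back to 1 by cutting the C–Pb bond.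

**10 to 8.** The four ester groups at B3, B5, D3 and D5 of the tetraester 8 are the activating groups of the annulation partner. They are removed by hydrolysis and decarboxylation, which a 2,4,6-trihydroxybenzoic acid (here the tetraacid 9) undergoes readily.

**8 to 5 and 6.** In each of rings B and D the two bonds from the hydroxyl-bearing carbons next to the biaryl carbon to the ester-bearing carbons are cut (B2–B3, B6–B5, D2–D3, D6–D5), four bonds in all. This is preferred to cutting the B–C and C–D biaryl bonds, which carry four ortho substituents each and are the hardest bonds in the molecule to make by coupling. In the bis-malonate 5 these bonds already exist as ordinary aryl–C(sp3) bonds, and the crowded biaryl arises by building a ring on a carbon that is already attached. The step gains two rings with all six oxygens in place, full symmetry and the chlorine already installed. The forward reaction consumes two molecules of dimethyl 3-oxoglutarate 6 for each molecule of 5: each malonate unit has to acylate both α-carbons of one molecule of 6, passing through the open-chain adduct 7.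

**5 to 3 and 4.** The two aryl–C(malonate) bonds are cut, leading to the dibromide 3 and two molecules of dimethyl malonate 4. A palladium-catalysed enolate arylation forms them directly. This avoids any benzylic halide of a trimethoxybenzene, a class that is too prone to self-alkylation to be homologated reliably.

**3 to 2 to 1.** The C–Br and C–Cl bonds are made by electrophilic substitution. The threefold symmetry of 1 leaves no regiochemical choice. Chlorine goes in first because monochlorination to 2 stops cleanly with one equivalent of reagent, and exhaustive bromination then fills the two remaining positions.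

## Alternatives that were turned down

**Alternative 1:** Here the four ring bonds of rings B and C that form in a two-fold cyclobutenone–alkyne benzannulation (Danheiser benzannulation) are disconnected. In the forward step two molecules of the cyclobutenone A1 open to vinylketenes, which add to the two triple bonds of the diyne A2. Four-electron ring opening, six-electron closure and tautomerisation give the quaterphenyl A3.
- For: one step assembles the whole A–B–C–D skeleton, including all three hindered biaryl bonds, without a biaryl coupling. On convergence this is stronger than the chosen route, which builds only the terphenyl in its key step.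
- Against: A3 has no chlorine. It has one C–H on each central ring (equivalent by symmetry) and four more on the outer rings, all on strongly activated rings. Chlorine would have to be put in at the end by an electrophilic substitution that picks one of two equivalent inner positions and avoids the outer rings, with nothing in the structure to direct it. A2 is a sensitive, electron-rich diyne, the second annulation must occur on an alkyne that already carries a bulky aryl group, and A1 needs its own multi-step preparation.
- Comparison: the chosen route carries chlorine from step 1. Its one statistical step acts on four truly equivalent sites, so only the number of substitutions is at issue, not their position.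

**Alternative 2:** Here the A–B and C–D bonds are disconnected. In the forward step the biaryl A4 is deprotonated once on each ring at a C–H between two methoxy groups. The dilithio species adds to the carbonyl of two molecules of the quinone monoketal A5 to give the bis(quinol ketal) A6, which must then be aromatised reductively.
- For: both hindered bonds are made by carbonyl addition to give an sp3 carbon, which tolerates ortho substitution better than a cross-coupling. The chlorine and the identity of every ring are fixed, so there is no statistical step. On that point it is stronger than the chosen route.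
- Against: it presupposes A4, whose own tetra-ortho-substituted bond still has to be made by coupling. Exact dilithiation with an alkyllithium in the presence of an aryl chloride is required. The carbonyl of A5 sits between two methoxy-substituted alkene carbons, so conjugate addition and electron transfer compete with 1,2-addition of a 2,6-dimethoxyaryllithium. A6 still needs deoxygenative aromatisation of two tertiary quinols and a twelve-fold demethylation.
- Comparison: the chosen strategy makes the B–C and C–D bonds without any coupling and attaches ring A to free phenols by a ligand coupling. It gives up the positional certainty of A6 in exchange.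

**Alternative 3:** Here the B–C and C–D bonds are disconnected. In the forward step the phenol A7 is arylated at both ortho positions by two equivalents of the aryllead reagent 11 to give the terphenyl A8.
- For: it is the shortest access to a chlorinated B–C–D terphenyl, one C–C bond-forming step from a simple phenol against five steps to 10. It uses the same ligand-coupling chemistry as step 7 of the chosen route. In step count to the terphenyl stage it is clearly superior.
- Against: in A8 rings B and D are fully methylated and the only free phenol is on ring C, which has no C–H left. Ring A would have to be attached at a C–H between two methoxy groups with no directing group. That means halogenation at one of four equivalent positions followed by a tetra-ortho-substituted cross-coupling, and the free, fully substituted ring C phenol invites dearomatising attack.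
- Comparison: the chosen route is longer to the terphenyl, but 10 arrives with rings B and D as free phloroglucinols, so the hydroxyl groups that direct the last arylation are already in place and ring C is masked.

Key step: step 4

## Route

Step 1
Reactants: 1 1,3,5-trimethoxybenzene
Product: 2 2-chloro-1,3,5-trimethoxybenzene
Conditions: NCS (1.0 equiv), MeCN, 0 °C to rt
Reagents that add atoms: N-chlorosuccinimide, O=C1CCC(=O)N1Cl
Why: Electrophilic aromatic chlorination; the three free positions of 1 are equivalent and each is ortho/para to three methoxy groups, and the chlorine lowers the reactivity enough for one equivalent of reagent to stop at the monochloride.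

Step 2
Reactants: 2 2-chloro-1,3,5-trimethoxybenzene
Product: 3 1,3-dibromo-5-chloro-2,4,6-trimethoxybenzene
Conditions: NBS (2.2 equiv), MeCN, rt to 40 °C
Reagents that add atoms: N-bromosuccinimide, O=C1CCC(=O)N1Br
Why: Exhaustive electrophilic aromatic bromination of the two remaining, equivalent positions, which takes up two molecules of the reagent; there is no regiochemical choice and a slight excess drives the second substitution.

Step 3
Reactants: 3 1,3-dibromo-5-chloro-2,4,6-trimethoxybenzene; 4 dimethyl malonate (two molecules)
Product: 5 tetramethyl 2,2'-(5-chloro-2,4,6-trimethoxy-1,3-phenylene)dimalonate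
Conditions: 4 (3 equiv), Pd(dba)2 (5 mol %), P(t-Bu)3·HBF4 (10 mol %), K3PO4 (6 equiv), toluene, 80 °C
Reagents that add atoms: dimethyl malonate (second molecule of 4), COC(=O)CC(=O)OC
Why: Palladium-catalysed α-arylation of a malonate enolate (enolate cross-coupling), established for 2,6-disubstituted aryl bromides with bulky trialkylphosphines; each C–Br bond takes up one molecule of 4, so two are consumed. Zerovalent palladium inserts into C–Br much faster than into the C–Cl bond shielded by two methoxy groups, and the crowded arylmalonate cannot be arylated a second time at carbon.

Step 4
Reactants: 5 tetramethyl 2,2'-(5-chloro-2,4,6-trimethoxy-1,3-phenylene)dimalonate; 6 dimethyl 3-oxoglutarate (two molecules)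
Product: 8 tetramethyl 5'-chloro-2,2'',4,4'',6,6''-hexahydroxy-2',4',6'-trimethoxy-[1,1':3',1''-terphenyl]-3,3'',5,5''-tetracarboxylate, via open-chain bis(C-acyl-oxoglutarate) adduct 7 (not isolated)
Conditions: NaOMe (8 equiv), 6 (3 equiv), xylene–diglyme, 135 °C, 6 added slowly, MeOH distilled off; then cold 1 M HCl
Reagents that add atoms: dimethyl 3-oxoglutarate (second molecule of 6), COC(=O)CC(=O)CC(=O)OC
Why: Sodium methoxide converts both malonate groups of 5 and the oxoglutarate 6 into enolates; at 135 °C with removal of methanol each arylmalonate enolate loses methoxide (E1cB) to give an aryl(methoxycarbonyl)ketene, whose sp carbon is acylated by a carbon enolate of its own molecule of 6, so that two molecules of 6 are taken up and the open-chain adduct 7 forms arm by arm. The remaining ester next to the aryl-bearing carbon is then attacked by the distal α-carbon of the same oxoglutarate unit, directly or after a second alkoxide loss to an acylketene, and enolisation gives the aromatic ring; in all, four molecules of methanol leave 5. The closest known reaction is the classical double Claisen condensation of a sodiomalonate with an acetonedicarboxylate to a phloroglucinol dicarboxylate, a (3+3) annulation. Rings B and D each close in the 6-exo-trig mode, the enolate carbon attacking an ester carbonyl whose oxygen stays outside the ring (6-exo-dig if the acylketene is the electrophile). No stereocentre survives, because the sp3 carbons of 7 all become aromatic. The step needs C,C- instead of C,O-diacylation and cross- instead of self-condensation of 6: alkoxide can reopen any 4-hydroxy-2-pyranone and return it to the open chain, deprotonation of the acidic, hydrogen-bonded phloroglucinol diester removes 8 from the equilibria, and slow addition of 6 keeps its self-condensation down. The two methoxy groups flanking each malonate carbon on ring C meet only a planar ketene and a planar enolate, since the aryl-bearing carbon never has to act as a nucleophile.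

Step 5
Reactants: 8 tetramethyl 5'-chloro-2,2'',4,4'',6,6''-hexahydroxy-2',4',6'-trimethoxy-[1,1':3',1''-terphenyl]-3,3'',5,5''-tetracarboxylate
Product: 10 5'-chloro-2',4',6'-trimethoxy-[1,1':3',1''-terphenyl]-2,2'',4,4'',6,6''-hexaol, via tetracarboxylic acid 9 (not isolated)
Conditions: KOH, H2O–MeOH (degassed), reflux, Ar; then 3 M HCl, 80 °C
Reagents that add atoms: none
Why: Ester saponification followed by decarboxylation of 2,4,6-trihydroxybenzoic acids, which lose CO2 on mild heating through their keto tautomers. The ring C methyl ethers and the C–Cl bond are inert to aqueous alkali and dilute acid, and air is excluded because the phenolates oxidise.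

Step 6
Reactants: 1 1,3,5-trimethoxybenzene
Product: 11 2,4,6-trimethoxyphenyllead triacetate
Conditions: Pb(OAc)4, CHCl3, rt, dark
Reagents that add atoms: lead tetraacetate, CC(=O)O[Pb](OC(C)=O)(OC(C)=O)OC(C)=O
Why: Direct electrophilic plumbation of a strongly activated arene by tetravalent lead, a known entry to polymethoxyaryllead triacetates; the reagent is used soon after isolation.

Step 7
Reactants: 10 5'-chloro-2',4',6'-trimethoxy-[1,1':3',1''-terphenyl]-2,2'',4,4'',6,6''-hexaol; 11 2,4,6-trimethoxyphenyllead triacetate
Product: 12 5''-chloro-2,2'',4,4'',6,6''-hexamethoxy-[1,1':3',1'':3'',1'''-quaterphenyl]-2',2''',4',4''',6',6'''-hexaol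
Conditions: 11 (0.8 equiv), pyridine (3 equiv), CHCl3, 40 °C; then dilute HCl
Reagents that add atoms: none
Why: Ortho C-arylation of an electron-rich phenol by an aryllead triacetate (Pinhey arylation): ligand exchange gives an aryloxy(aryl)lead diacetate, ligand coupling delivers the aryl group to the ortho carbon, and the dienone re-aromatises with release of divalent lead. The four C–H positions of 10 are equivalent, so only the number of aryl groups needs control, which a deficit of 11 and recycling of 10 provide; ring C, fully substituted and methylated, cannot react.

Step 8
Reactants: 12 5''-chloro-2,2'',4,4'',6,6''-hexamethoxy-[1,1':3',1'':3'',1'''-quaterphenyl]-2',2''',4',4''',6',6'''-hexaol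
Product: 13 5''-chloro-[1,1':3',1'':3'',1'''-quaterphenyl]-2,2',2'',2''',4,4',4'',4''',6,6',6'',6'''-dodecaol
Conditions: BBr3 (15 equiv), CH2Cl2, −78 °C to rt; then ice/H2O
Reagents that add atoms: none
Why: Lewis-acid cleavage of aryl methyl ethers (complexation at oxygen, bromide attack at methyl). The aryl chloride and the biaryl bonds are inert, and the twisted methoxy groups of ring C should cleave as readily as those of ring A.

## Compound list

1 | 1,3,5-trimethoxybenzene | COc1cc(OC)cc(OC)c1 | starting material
2 | 2-chloro-1,3,5-trimethoxybenzene | COc1cc(OC)c(Cl)c(OC)c1 | intermediate
3 | 1,3-dibromo-5-chloro-2,4,6-trimethoxybenzene | COc1c(Br)c(OC)c(Cl)c(OC)c1Br | intermediate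
4 | dimethyl malonate | COC(=O)CC(=O)OC | starting material
5 | tetramethyl 2,2'-(5-chloro-2,4,6-trimethoxy-1,3-phenylene)dimalonate | COC(=O)C(C(=O)OC)c1c(OC)c(Cl)c(OC)c(C(C(=O)OC)C(=O)OC)c1OC | intermediate
6 | dimethyl 3-oxoglutarate (dimethyl 3-oxopentanedioate) | COC(=O)CC(=O)CC(=O)OC | starting material
7 | hexamethyl 1,1'-(5-chloro-2,4,6-trimethoxy-1,3-phenylene)bis(2,4-dioxopentane-1,3,5-tricarboxylate), mixture of epimerisable stereoisomers and enol tautomers | COC(=O)CC(=O)C(C(=O)OC)C(=O)C(C(=O)OC)c1c(OC)c(Cl)c(OC)c(C(C(=O)OC)C(=O)C(C(=O)OC)C(=O)CC(=O)OC)c1OC | intermediate
8 | tetramethyl 5'-chloro-2,2'',4,4'',6,6''-hexahydroxy-2',4',6'-trimethoxy-[1,1':3',1''-terphenyl]-3,3'',5,5''-tetracarboxylate | COC(=O)c1c(O)c(C(=O)OC)c(O)c(-c2c(OC)c(Cl)c(OC)c(-c3c(O)c(C(=O)OC)c(O)c(C(=O)OC)c3O)c2OC)c1O | intermediate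
9 | 5'-chloro-2,2'',4,4'',6,6''-hexahydroxy-2',4',6'-trimethoxy-[1,1':3',1''-terphenyl]-3,3'',5,5''-tetracarboxylic acid | OC(=O)c1c(O)c(C(=O)O)c(O)c(-c2c(OC)c(Cl)c(OC)c(-c3c(O)c(C(=O)O)c(O)c(C(=O)O)c3O)c2OC)c1O | intermediate
10 | 5'-chloro-2',4',6'-trimethoxy-[1,1':3',1''-terphenyl]-2,2'',4,4'',6,6''-hexaol | Oc1cc(O)c(-c2c(OC)c(Cl)c(OC)c(-c3c(O)cc(O)cc3O)c2OC)c(O)c1 | intermediate
11 | 2,4,6-trimethoxyphenyllead triacetate | COc1cc(OC)c([Pb](OC(C)=O)(OC(C)=O)OC(C)=O)c(OC)c1 | intermediate
12 | 5''-chloro-2,2'',4,4'',6,6''-hexamethoxy-[1,1':3',1'':3'',1'''-quaterphenyl]-2',2''',4',4''',6',6'''-hexaol | COc1cc(OC)c(-c2c(O)cc(O)c(-c3c(OC)c(Cl)c(OC)c(-c4c(O)cc(O)cc4O)c3OC)c2O)c(OC)c1 | intermediate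
13 | 5''-chloro-[1,1':3',1'':3'',1'''-quaterphenyl]-2,2',2'',2''',4,4',4'',4''',6,6',6'',6'''-dodecaol (CNP0271703.0) | Oc1cc(O)c(-c2c(O)cc(O)c(-c3c(O)c(Cl)c(O)c(-c4c(O)cc(O)cc4O)c3O)c2O)c(O)c1 | target

## Step count and least certain steps

Total step count: 8. Longest linear sequence: 7 (steps 1, 2, 3, 4, 5, 7, 8); step 6 is a one-step branch from 1.

**Step 4 (key step).** The intermolecular acylation may fail to compete. Loss of methoxide from a stabilised, hindered arylmalonate enolate is slow, and at the temperature it needs 6 can condense with itself. Because each arm needs its own molecule of 6, one arm may react and the other not, or the sequence may stall at the C,O-diacylated pyranone.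

The fallback sets out from 5 and returns to the route at 7. Half-saponification of each malonate (KOH, 2 equiv, MeOH–H2O, 0 °C, then cold dilute HCl; the carboxylate formed protects the second ester of the same malonate) should give the bis(half-ester) 2,2'-(5-chloro-2,4,6-trimethoxy-1,3-phenylene)bis(3-methoxy-3-oxopropanoic acid) F1, kept cold to avoid decarboxylation. Oxalyl chloride with catalytic DMF in CH2Cl2 at 0 °C should give the bis(acid chloride) dimethyl 2,2'-(5-chloro-2,4,6-trimethoxy-1,3-phenylene)bis(3-chloro-3-oxopropanoate) F2. Added to the magnesium enolate of 6 (2.2 equiv of 6, MgCl2, Et3N, MeCN, 0 °C), F2 loses HCl to the same aryl(methoxycarbonyl)ketene, now at 0 °C instead of 135 °C. C-acylation of the magnesium chelate, one molecule of 6 per arm, should give 7 as an isolable compound, and closure of 7 with NaOMe in MeOH–toluene at reflux then gives 8.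

**Step 7.** Control over the number of aryl groups may be lost, through second and third arylations on the same or the other ring. Conversion may also be poor, because ligand coupling between a 2,6-dimethoxyaryl group on lead and a carbon flanked by two hydroxyls forms a tetra-ortho-substituted bond and competes with reductive decomposition of the lead reagent.

The fallback sets out from 10 and returns at 13. Exhaustive O-methylation (Me2SO4, K2CO3, acetone, reflux) should give 5'-chloro-2,2',2'',4,4',4'',6,6',6''-nonamethoxy-1,1':3',1''-terphenyl F3. One equivalent of NBS in MeCN should brominate one of the four equivalent positions to give 3-bromo-5'-chloro-2,2',2'',4,4',4'',6,6',6''-nonamethoxy-1,1':3',1''-terphenyl F4, which as a non-polar ether is easily separated from unreacted F3 and dibromides. Suzuki–Miyaura coupling of F4 with commercial (2,4,6-trimethoxyphenyl)boronic acid (Pd(OAc)2, SPhos, K3PO4, toluene–H2O, 100 °C; the bromide should react before the chloride) should give 5''-chloro-2,2',2'',2''',4,4',4'',4''',6,6',6'',6'''-dodecamethoxy-1,1':3',1'':3'',1'''-quaterphenyl F5. BBr3 under the conditions of step 8 then gives 13.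

**Step 3.** The coupling may stall after the first arylation, because the arylmalonate formed is present as its enolate and makes the ring more electron-rich, slowing the second oxidative addition. Hydrodebromination and, at higher temperature, insertion into the C–Cl bond are the other failure modes.

The fallback sets out from 1 and returns at 5, with the chlorine introduced last. NBS (2.0 equiv, MeCN) should give 2,4-dibromo-1,3,5-trimethoxybenzene F6. Coupling with two molecules of 4 under the catalyst of step 3 can now be forced with more catalyst and higher temperature, because no C–Cl bond is present, and should give tetramethyl 2,2'-(2,4,6-trimethoxy-1,3-phenylene)dimalonate F7. NCS in MeCN then chlorinates the single remaining ring position, which three methoxy groups activate, while the weakly enolised malonate C–H bonds stay untouched under neutral conditions, to give 5.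

## Further compounds

F1 | step 4 | 2,2'-(5-chloro-2,4,6-trimethoxy-1,3-phenylene)bis(3-methoxy-3-oxopropanoic acid), mixture of epimerisable diastereomers | COC(=O)C(C(=O)O)c1c(OC)c(Cl)c(OC)c(C(C(=O)O)C(=O)OC)c1OC
F2 | step 4 | dimethyl 2,2'-(5-chloro-2,4,6-trimethoxy-1,3-phenylene)bis(3-chloro-3-oxopropanoate), mixture of epimerisable diastereomers | COC(=O)C(C(Cl)=O)c1c(OC)c(Cl)c(OC)c(C(C(Cl)=O)C(=O)OC)c1OC
F3 | step 7 | 5'-chloro-2,2',2'',4,4',4'',6,6',6''-nonamethoxy-1,1':3',1''-terphenyl | COc1cc(OC)c(-c2c(OC)c(Cl)c(OC)c(-c3c(OC)cc(OC)cc3OC)c2OC)c(OC)c1
F4 | step 7 | 3-bromo-5'-chloro-2,2',2'',4,4',4'',6,6',6''-nonamethoxy-1,1':3',1''-terphenyl | COc1cc(OC)c(-c2c(OC)c(Cl)c(OC)c(-c3c(OC)cc(OC)c(Br)c3OC)c2OC)c(OC)c1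
F5 | step 7 | 5''-chloro-2,2',2'',2''',4,4',4'',4''',6,6',6'',6'''-dodecamethoxy-1,1':3',1'':3'',1'''-quaterphenyl | COc1cc(OC)c(-c2c(OC)cc(OC)c(-c3c(OC)c(Cl)c(OC)c(-c4c(OC)cc(OC)cc4OC)c3OC)c2OC)c(OC)c1
F6 | step 3 | 2,4-dibromo-1,3,5-trimethoxybenzene | COc1cc(OC)c(Br)c(OC)c1Br
F7 | step 3 | tetramethyl 2,2'-(2,4,6-trimethoxy-1,3-phenylene)dimalonate | COC(=O)C(C(=O)OC)c1c(OC)cc(OC)c(C(C(=O)OC)C(=O)OC)c1OC
A1 | alternative 1 | 3-ethoxy-4-(2,4,6-trimethoxyphenyl)cyclobut-2-en-1-one (racemic) | CCOC1=CC(=O)C1c1c(OC)cc(OC)cc1OC
A2 | alternative 1 | 1,4-diethoxybuta-1,3-diyne | CCOC#CC#COCC
A3 | alternative 1 | 4',4'',6',6''-tetraethoxy-2,2''',4,4''',6,6'''-hexamethoxy-[1,1':3',1'':3'',1'''-quaterphenyl]-2',2''-diol | COc1cc(OC)c(-c2c(OCC)cc(OCC)c(-c3c(OCC)cc(OCC)c(-c4c(OC)cc(OC)cc4OC)c3O)c2O)c(OC)c1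
A4 | alternative 2 | 3-chloro-2,2',4,4',6,6'-hexamethoxy-1,1'-biphenyl | COc1cc(OC)c(-c2c(OC)cc(OC)c(Cl)c2OC)c(OC)c1
A5 | alternative 2 | 2,4,4,6-tetramethoxycyclohexa-2,5-dien-1-one | COC1=CC(OC)(OC)C=C(OC)C1=O
A6 | alternative 2 | 1,1'-(5-chloro-2,2',4,4',6,6'-hexamethoxy-[1,1'-biphenyl]-3,3'-diyl)bis(2,4,4,6-tetramethoxycyclohexa-2,5-dien-1-ol) | COC1=CC(OC)(OC)C=C(OC)C1(O)c1c(OC)cc(OC)c(-c2c(OC)c(Cl)c(OC)c(C3(O)C(OC)=CC(OC)(OC)C=C3OC)c2OC)c1OC
A7 | alternative 3 | 4-chloro-3,5-dimethoxyphenol | COc1cc(O)cc(OC)c1Cl
A8 | alternative 3 | 4-chloro-3,5-dimethoxy-2,6-bis(2,4,6-trimethoxyphenyl)phenol | COc1cc(OC)c(-c2c(O)c(-c3c(OC)cc(OC)cc3OC)c(OC)c(Cl)c2OC)c(OC)c1
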